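The numbers in the tables stem from a simulated flask with constants of no real substance, and the scatter is random.

**Small charge.** A small charge of Q, cQ 5 mM against cJ 0.10 M, stood in the oak flask with D, and I wanted to know what each way of charging these amounts leaves as L.

| flask | J | D | Q | remark | time |
|---|---|---|---|---|---|
| oak | 0.10 M | 0.11 M | 5 mM | run made earlier |  |
| larch | 0.10 M | 0.11 M | 2.5 mM | run made earlier |  |
| cedar | 0.10 M | 0.11 M | 10 mM | run made earlier |  |
| midnight | 0.10 M | 0.110 M | 5.00 mM | one stirred flow tank at steady state, fed with the mixture as stated, mean residence time 2.0 min |  |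
| summer | 0.10 M (fed, over 1.60 min) | 0.110 M | 5.00 mM | all but J at the start; J goes in evenly over 1.60 min, the run ends at 2.0 min | 2.0 min |
| autumn | 0.10 M | 0.110 M | 5.00 mM | a closed flask charged with all of it at once and left for 2.0 min | 2.0 min |
| winter | 0.10 M | 0.110 M (fed, over 1.60 min) | 5.00 mM | all but D at the start; D goes in evenly over 1.60 min, the run ends at 2.0 min | 2.0 min |

| run | time / s | L / % | J / % |
|---|---|---|---|
| oak | 10.0 | 0.5 | 91.1 |
| oak | 20.0 | 2.1 | 83.6 |
| oak | 30.0 | 3.5 | 78.9 |
| oak | 60.0 | 8.4 | 68.2 |
| oak | 120 | 18.9 | 57.7 |
| larch | 15.0 | 1.2 | 87.8 |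
| larch | 30.0 | 3.2 | 79.9 |
| larch | 40.0 | 4.2 | 76.0 |
| larch | 60.0 | 8.0 | 68.6 |
| larch | 80.0 | 12.3 | 63.0 |
| cedar | 15.0 | 1.0 | 83.4 |
| cedar | 30.0 | 2.1 | 75.3 |
| cedar | 40.0 | 4.5 | 71.0 |
| cedar | 60.0 | 8.2 | 64.0 |
| cedar | 80.0 | 11.5 | 59.9 |

(standard deviation of a reading: 0.5 percentage points)

- the stated concentrations are those of everything mixed, before any reaction; amounts are the same in each set-up
- the numbers in the tables scatter by 0.5 percentage points (one standard deviation)
- candidate steps: J + D <-> E; E <-> L + X; X -> Z; J + Q -> G
- the feed brings no volume worth counting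
- the earlier runs were made in a closed, stirred flask

- the set-up with the highest amount of L at the outlet or at the end, in percent of the J put in ("none" if the first two lie within 2 percentage points) (midnight / summer / autumn / winter / none)
- amount of L at the outlet or at the end, in percent of the J put in, midnight
- amount of L at the outlet or at the end, in percent of the J put in, summer
- amount of L at the outlet or at the end, in percent of the J put in, autumn
- amount of L at the outlet or at the end, in percent of the J put in, winter

**The curve.** In oak, J fell by 8.9 percentage points in the first 10.0 s while L read 0.5%, so L began with an induction period. The J missing and not found as L read 18 points at 30.0 s, then 23 points at 60.0 s and 23 points at 120 s, so the knee lay before 60.0 s. I booked the Q charge, 5.00% of J, as G, which left E level at 18.4%. Over that level stretch the L reading rose from 8.4% to 18.9%.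

**Turnover time.** From this I read 1.75 min, the turnover time of E: the standing E divided by the rate at which L grows. Autumn has oak's recipe, so I expected the oak reading, 18.9%. A feed over 1.60 min puts the charge in 0.800 min late on average, so for summer and winter I took off the L that E makes in that delay. That left 10.5%, less than autumn. I had no reading of E for the midnight tank and reckoned no figure for it.

**The forecast.** The forecast named autumn, with 16.5% for midnight, 10.5% for summer, 18.7% for autumn and 10.5% for winter, the fed figures coming from “stepwise hand integration”.

**The flask.** Best came out autumn, with 18.5%, against 14.8% for midnight, 10.8% for summer and 10.8% for winter.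

    J + D ⇌ E (K = 8.50 M⁻¹, k = 0.0764 M⁻¹ s⁻¹)
    E ⇌ L + X (K = 0.0422 M, k = 0.0108 s⁻¹)
    X → Z (k = 0.00177 s⁻¹)
    J + Q → G (k = 0.490 M⁻¹ s⁻¹)

**Longer wait.** In summer, E stood at 15.8% at 1.60 min and 18.6% at 2.00 min. Over that span the turnover time gives 3.9 points of new L, and L went from 6.73% to 10.8%. The neighbouring flask was summer left until 3.0 min, with E at 19.7% at the end. From 10.8%, the same reckoning gave 21.4%. That flask held less, yet it stood above autumn's figure at 2.0 min, with L at 19.9%.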